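**Retrosynthetic overview**
- Feature used: in the trans-2-aryl-3-methyl-2,3-dihydro-1,4-benzodioxine, C2 (benzylic, bonded to O1 and the syringyl ring; C7 in neolignan numbering) and C3 (bonded to the methyl group and O4; C8) are adjacent stereocentres. Once the O1–C8a aryl ether bond is cut, C2 is the carbinol carbon of an aryl ketone and C3 is an epimerisable alpha-aryloxy carbon.
- Target ⇐ its silyl ether ⇐ copper-catalysed closure of the O1–C8a bond from the (1R,2R) bromo alcohol. The dioxane is the only ring made and is closed in the last step but one.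
- (1R,2R) bromo alcohol ⇐ racemic alpha-aryloxy ketone by asymmetric transfer hydrogenation with dynamic kinetic resolution, which sets C7 and C8 together.
- Ketone ⇐ Williamson C8–O4 bond between 2-bromo-6-methoxy-4-[(E)-prop-1-enyl]phenol (5-bromovanillin, EtMgBr, dehydration) and the alpha-bromopropiophenone (syringaldehyde: silylation, EtMgBr, MnO2, CuBr2).

Key step: step 8

Assumption: C7/C8 (neolignan numbering) are C2/C3 of the benzodioxine; the syn (threo) outcome of step 8 is expected by analogy with related alpha-alkoxy and alpha-aryloxy ketones and has not been established for this substrate.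

**Step 1**
Reactants: 1 5-bromovanillin (3-bromo-4-hydroxy-5-methoxybenzaldehyde); 2 ethylmagnesium bromide
Product: 3 racemic 2-bromo-4-(1-hydroxypropyl)-6-methoxyphenol
Conditions: EtMgBr (3.2 equiv), THF, 0 °C to rt; aq. NH4Cl
Reagents that add atoms: ethylmagnesium bromide 2, CC[Mg]Br
Why: Grignard 1,2-addition to the aldehyde after the first equivalent has deprotonated the phenol; the electron-rich aryl bromide should not undergo Br/Mg exchange with EtMgBr at this temperature, and the racemic carbinol centre is removed in step 2.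

**Step 2**
Reactants: 3 racemic 2-bromo-4-(1-hydroxypropyl)-6-methoxyphenol
Product: 4 2-bromo-6-methoxy-4-[(E)-prop-1-enyl]phenol
Conditions: p-TsOH·H2O (2 mol %), toluene (dilute), reflux, Dean–Stark
Reagents that add atoms: none
Why: acid-catalysed E1 dehydration of a para-hydroxybenzylic alcohol through the quinone-methide-like benzylic cation should give the conjugated, thermodynamically preferred (E)-propenyl arene.

**Step 3**
Reactants: 5 syringaldehyde (4-hydroxy-3,5-dimethoxybenzaldehyde)
Product: 6 3,5-dimethoxy-4-(triisopropylsilyloxy)benzaldehyde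
Conditions: TIPSCl, imidazole, DMF, rt to 40 °C
Reagents that add atoms: triisopropylsilyl chloride (TIPSCl), CC(C)[Si](Cl)(C(C)C)C(C)C
Why: imidazole-promoted silyl ether formation on the acidic phenol; the bulky silyl group is chosen to survive the Grignard, oxidation, bromination and carbonate steps that follow.

**Step 4**
Reactants: 6 3,5-dimethoxy-4-(triisopropylsilyloxy)benzaldehyde; 2 ethylmagnesium bromide
Product: 7 racemic 1-[3,5-dimethoxy-4-(triisopropylsilyloxy)phenyl]propan-1-ol
Conditions: EtMgBr (1.3 equiv), THF, 0 °C; aq. NH4Cl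
Reagents that add atoms: ethylmagnesium bromide 2, CC[Mg]Br
Why: Grignard addition to a non-enolisable aryl aldehyde; the carbinol centre is racemic and is oxidised in the next step.

**Step 5**
Reactants: 7 racemic 1-[3,5-dimethoxy-4-(triisopropylsilyloxy)phenyl]propan-1-ol
Product: 8 1-[3,5-dimethoxy-4-(triisopropylsilyloxy)phenyl]propan-1-one
Conditions: MnO2 (activated, excess), CH2Cl2, rt
Reagents that add atoms: none
Why: MnO2 oxidation of an electron-rich benzylic alcohol to the aryl ketone, neutral conditions that leave the aryl silyl ether untouched.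

**Step 6**
Reactants: 8 1-[3,5-dimethoxy-4-(triisopropylsilyloxy)phenyl]propan-1-one
Product: 9 racemic 2-bromo-1-[3,5-dimethoxy-4-(triisopropylsilyloxy)phenyl]propan-1-one
Conditions: CuBr2 (2.1 equiv), EtOAc/CHCl3 (1:1), reflux
Reagents that add atoms: copper dibromide CuBr2, Br[Cu]Br
Why: CuBr2 alpha-bromination of a ketone through its enol, which is selective for the alpha carbon over the ketone-deactivated ring positions; the new centre is racemic and is substituted in step 7.

**Step 7**
Reactants: 4 2-bromo-6-methoxy-4-[(E)-prop-1-enyl]phenol; 9 racemic 2-bromo-1-[3,5-dimethoxy-4-(triisopropylsilyloxy)phenyl]propan-1-one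
Product: 10 racemic 2-[2-bromo-6-methoxy-4-[(E)-prop-1-enyl]phenoxy]-1-[3,5-dimethoxy-4-(triisopropylsilyloxy)phenyl]propan-1-one
Conditions: K2CO3, acetone, reflux
Reagents that add atoms: none
Why: Williamson ether synthesis, an SN2 displacement of the carbonyl-activated secondary bromide by the potassium phenoxide; the C8 centre is racemic here, which is what step 8 requires.

**Step 8**
Reactants: 10 racemic 2-[2-bromo-6-methoxy-4-[(E)-prop-1-enyl]phenoxy]-1-[3,5-dimethoxy-4-(triisopropylsilyloxy)phenyl]propan-1-one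
Product: 11 (1R,2R)-2-[2-bromo-6-methoxy-4-[(E)-prop-1-enyl]phenoxy]-1-[3,5-dimethoxy-4-(triisopropylsilyloxy)phenyl]propan-1-ol
Conditions: RuCl(p-cymene)[(S,S)-TsDPEN] (2 mol %), HCO2H (3 equiv), DBU (4 equiv), DMF, 40 °C
Reagents that add atoms: none
Why: Noyori–Ikariya-type asymmetric transfer hydrogenation run as a dynamic kinetic resolution: the ruthenium amide takes hydride and proton from formic acid with loss of CO2, and the resulting Ru–H/N–H species passes both to the C7 carbonyl through an outer-sphere six-membered transition state, forming only the C7–H and O–H bonds. The closest known reaction type is the ruthenium–TsDPEN transfer hydrogenation of racemic alpha-alkoxy and alpha-aryloxy ketones with epimerisation of the alpha carbon in the flask. No ring is closed in this step. C7 is set by the catalyst, since with the (S,S)-ligand the ketone aryl group sits under the p-cymene ring (CH/π contact) and hydride adds to the carbonyl face that gives the 1R carbinol, as for other alpha-heteroatom-substituted aryl ketones. C8 is set by the resolution, since DBU interconverts the ketone enantiomers through the enolate of the C8–H (acidified by the ketone and the aryloxy oxygen) and the catalyst should reduce faster the 8R enantiomer, whose polar Felkin–Anh arrangement (aryloxy group anti to the incoming hydride, hydride passing the C8–H) coincides with the catalyst-preferred face, which leads to the syn (1R,2R) alcohol. The step needs syn over anti selectivity and epimerisation faster than reduction; the electron-rich, slowly reduced aryl ketone and the basic formate medium favour the latter, and the propenyl group, aryl bromide and silyl ether are inert to the ruthenium hydride.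

**Step 9**
Reactants: 11 (1R,2R)-2-[2-bromo-6-methoxy-4-[(E)-prop-1-enyl]phenoxy]-1-[3,5-dimethoxy-4-(triisopropylsilyloxy)phenyl]propan-1-ol
Product: 12 [4-[(2R,3R)-5-methoxy-3-methyl-7-[(E)-prop-1-enyl]-2,3-dihydro-1,4-benzodioxin-2-yl]-2,6-dimethoxyphenoxy]triisopropylsilane
Conditions: CuI (10 mol %), 1,10-phenanthroline (20 mol %), Cs2CO3 (2 equiv), toluene, 110 °C, argon
Reagents that add atoms: none
Why: Ullmann-type copper-catalysed intramolecular O-arylation of the caesium alkoxide by the neighbouring aryl bromide closes the six-membered dioxane; no bond at C7 or C8 is broken, so the syn alcohol should give the trans (2R,3R) ring with retention at both centres.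

**Step 10**
Reactants: 12 [4-[(2R,3R)-5-methoxy-3-methyl-7-[(E)-prop-1-enyl]-2,3-dihydro-1,4-benzodioxin-2-yl]-2,6-dimethoxyphenoxy]triisopropylsilane
Product: 13 4-[(2R,3R)-5-methoxy-3-methyl-7-[(E)-prop-1-enyl]-2,3-dihydro-1,4-benzodioxin-2-yl]-2,6-dimethoxyphenol (CNP0227775.1)
Conditions: Bu4NF (1.2 equiv), AcOH (1.2 equiv), THF, 0 °C
Reagents that add atoms: none
Why: fluoride-mediated cleavage of the aryl silyl ether (desilylation), buffered with acetic acid so that the electron-rich phenol is not left as an air-sensitive phenoxide; the stereocentres and the (E)-alkene are not involved.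

**Compound list**
1 | 5-bromovanillin | O=Cc1cc(Br)c(O)c(OC)c1 | starting material
2 | ethylmagnesium bromide | CC[Mg]Br | starting material
3 | racemic 2-bromo-4-(1-hydroxypropyl)-6-methoxyphenol | CCC(O)c1cc(Br)c(O)c(OC)c1 | intermediate
4 | 2-bromo-6-methoxy-4-[(E)-prop-1-enyl]phenol | C/C=C/c1cc(Br)c(O)c(OC)c1 | intermediate
5 | syringaldehyde | O=Cc1cc(OC)c(O)c(OC)c1 | starting material
6 | 3,5-dimethoxy-4-(triisopropylsilyloxy)benzaldehyde | O=Cc1cc(OC)c(O[Si](C(C)C)(C(C)C)C(C)C)c(OC)c1 | intermediate
7 | racemic 1-[3,5-dimethoxy-4-(triisopropylsilyloxy)phenyl]propan-1-ol | CCC(O)c1cc(OC)c(O[Si](C(C)C)(C(C)C)C(C)C)c(OC)c1 | intermediate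
8 | 1-[3,5-dimethoxy-4-(triisopropylsilyloxy)phenyl]propan-1-one | CCC(=O)c1cc(OC)c(O[Si](C(C)C)(C(C)C)C(C)C)c(OC)c1 | intermediate
9 | racemic 2-bromo-1-[3,5-dimethoxy-4-(triisopropylsilyloxy)phenyl]propan-1-one | CC(Br)C(=O)c1cc(OC)c(O[Si](C(C)C)(C(C)C)C(C)C)c(OC)c1 | intermediate
10 | racemic 2-[2-bromo-6-methoxy-4-[(E)-prop-1-enyl]phenoxy]-1-[3,5-dimethoxy-4-(triisopropylsilyloxy)phenyl]propan-1-one | C/C=C/c1cc(OC)c(OC(C)C(=O)c2cc(OC)c(O[Si](C(C)C)(C(C)C)C(C)C)c(OC)c2)c(Br)c1 | intermediate
11 | (1R,2R)-2-[2-bromo-6-methoxy-4-[(E)-prop-1-enyl]phenoxy]-1-[3,5-dimethoxy-4-(triisopropylsilyloxy)phenyl]propan-1-ol | O[C@H](c1cc(OC)c(O[Si](C(C)C)(C(C)C)C(C)C)c(OC)c1)[C@@H](C)Oc1c(Br)cc(/C=C/C)cc1OC | intermediate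
12 | [4-[(2R,3R)-5-methoxy-3-methyl-7-[(E)-prop-1-enyl]-2,3-dihydro-1,4-benzodioxin-2-yl]-2,6-dimethoxyphenoxy]triisopropylsilane | C/C=C/c1cc(OC)c2c(c1)O[C@H](c1cc(OC)c(O[Si](C(C)C)(C(C)C)C(C)C)c(OC)c1)[C@@H](C)O2 | intermediate
13 | 4-[(2R,3R)-5-methoxy-3-methyl-7-[(E)-prop-1-enyl]-2,3-dihydro-1,4-benzodioxin-2-yl]-2,6-dimethoxyphenol | C/C=C/c1cc(OC)c2c(c1)O[C@H](c1cc(OC)c(O)c(OC)c1)[C@@H](C)O2 | target

**Step count**
Total: 10 steps. Longest linear sequence: 8 steps (5 → 6 → 7 → 8 → 9 → 10 → 11 → 12 → 13; steps 3 to 10).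

**Steps most likely to fail**

Step 8. Epimerisation at C8 may be slower than reduction, or the catalyst may discriminate poorly between the syn and anti transition states; either would give diastereomer mixtures or an alcohol of low enantiomeric purity. The fallback takes C8 from the chiral pool instead of from the resolution.
- Setting out from phenol 4, a Mitsunobu reaction with ethyl (S)-lactate (PPh3, DIAD, THF, 0 °C to rt) should give, with inversion, ethyl (2R)-2-[2-bromo-6-methoxy-4-[(E)-prop-1-enyl]phenoxy]propanoate F1.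
- Aminolysis with MeNH(OMe)·HCl and i-PrMgCl (THF, −20 °C) would give the Weinreb amide (2R)-2-[2-bromo-6-methoxy-4-[(E)-prop-1-enyl]phenoxy]-N-methoxy-N-methylpropanamide F2.
- Commercial 4-bromo-2,6-dimethoxyphenol would be silylated (TIPSCl, imidazole, DMF) to (4-bromo-2,6-dimethoxyphenoxy)triisopropylsilane F3 and converted with Mg in THF into [3,5-dimethoxy-4-(triisopropylsilyloxy)phenyl]magnesium bromide F4.
- Addition of F4 to F2 (THF, −20 to 0 °C) should give the ketone (2R)-2-[2-bromo-6-methoxy-4-[(E)-prop-1-enyl]phenoxy]-1-[3,5-dimethoxy-4-(triisopropylsilyloxy)phenyl]propan-1-one F5.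
- Reduction of F5 with the same RuCl(p-cymene)[(S,S)-TsDPEN] in HCO2H/Et3N (5:2), an acidic medium that should leave C8 untouched, would set only C7 under catalyst control and come back to the route at alcohol 11.

Step 9. Oxidative addition and C–O coupling at the electron-rich, ortho-substituted aryl bromide may be sluggish, with protodebromination or base-induced loss of the silyl group competing. The fallback closes the ring through the other C–O bond (C7–O) instead of the aryl C–O bond.
- Setting out from alcohol 11, Miyaura borylation (B2pin2, Pd(dppf)Cl2, KOAc, dioxane, 90 °C) should give (1R,2R)-2-[2-methoxy-4-[(E)-prop-1-enyl]-6-(4,4,5,5-tetramethyl-1,3,2-dioxaborolan-2-yl)phenoxy]-1-[3,5-dimethoxy-4-(triisopropylsilyloxy)phenyl]propan-1-ol F6.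
- Oxidation (NaBO3·4H2O, THF/H2O, rt) would give the phenol (1R,2R)-2-[2-hydroxy-6-methoxy-4-[(E)-prop-1-enyl]phenoxy]-1-[3,5-dimethoxy-4-(triisopropylsilyloxy)phenyl]propan-1-ol F7.
- Catalytic p-TsOH in CH2Cl2 at 0 °C to rt should ionise the benzylic alcohol to the para-silyloxy-stabilised cation, which the phenol captures reversibly. Under this thermodynamic control the fixed C8 (R) centre should direct C7 to the trans (2R,3R) ring, and the route is rejoined at silyl ether 12.

Step 2. Acid may trigger cationic oligomerisation of the quinone-methide-like intermediate and of the electron-rich propenylphenol, and the E selectivity may be incomplete. The fallback avoids the benzylic alcohol and the acid altogether.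
- Setting out from aldehyde 1, a Wittig olefination with ethylidenetriphenylphosphorane F8 (from ethyltriphenylphosphonium bromide and KOtBu, 2.2 equiv each, THF, 0 °C to rt; one equivalent is consumed by the phenol) should give phenol 4 mixed with 2-bromo-6-methoxy-4-[(Z)-prop-1-enyl]phenol F9.
- Isomerisation of the mixture with PdCl2(MeCN)2 (catalytic, CH2Cl2, rt) should convert F9 into the more stable (E)-isomer and come back to the route at phenol 4.

**Further compounds**
F1 | step 8 | ethyl (2R)-2-[2-bromo-6-methoxy-4-[(E)-prop-1-enyl]phenoxy]propanoate | C[C@@H](Oc1c(Br)cc(/C=C/C)cc1OC)C(=O)OCC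
F2 | step 8 | (2R)-2-[2-bromo-6-methoxy-4-[(E)-prop-1-enyl]phenoxy]-N-methoxy-N-methylpropanamide | C[C@@H](Oc1c(Br)cc(/C=C/C)cc1OC)C(=O)N(C)OC
F3 | step 8 | (4-bromo-2,6-dimethoxyphenoxy)triisopropylsilane | COc1cc(Br)cc(OC)c1O[Si](C(C)C)(C(C)C)C(C)C
F4 | step 8 | [3,5-dimethoxy-4-(triisopropylsilyloxy)phenyl]magnesium bromide | COc1cc([Mg]Br)cc(OC)c1O[Si](C(C)C)(C(C)C)C(C)C
F5 | step 8 | (2R)-2-[2-bromo-6-methoxy-4-[(E)-prop-1-enyl]phenoxy]-1-[3,5-dimethoxy-4-(triisopropylsilyloxy)phenyl]propan-1-one | C[C@@H](Oc1c(Br)cc(/C=C/C)cc1OC)C(=O)c1cc(OC)c(O[Si](C(C)C)(C(C)C)C(C)C)c(OC)c1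
F6 | step 9 | (1R,2R)-2-[2-methoxy-4-[(E)-prop-1-enyl]-6-(4,4,5,5-tetramethyl-1,3,2-dioxaborolan-2-yl)phenoxy]-1-[3,5-dimethoxy-4-(triisopropylsilyloxy)phenyl]propan-1-ol | O[C@H](c1cc(OC)c(O[Si](C(C)C)(C(C)C)C(C)C)c(OC)c1)[C@@H](C)Oc1c(B2OC(C)(C)C(C)(C)O2)cc(/C=C/C)cc1OC
F7 | step 9 | (1R,2R)-2-[2-hydroxy-6-methoxy-4-[(E)-prop-1-enyl]phenoxy]-1-[3,5-dimethoxy-4-(triisopropylsilyloxy)phenyl]propan-1-ol | O[C@H](c1cc(OC)c(O[Si](C(C)C)(C(C)C)C(C)C)c(OC)c1)[C@@H](C)Oc1c(O)cc(/C=C/C)cc1OC
F8 | step 2 | ethylidenetriphenylphosphorane | CC=P(c1ccccc1)(c1ccccc1)c1ccccc1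
F9 | step 2 | 2-bromo-6-methoxy-4-[(Z)-prop-1-enyl]phenol | C/C=C\c1cc(Br)c(O)c(OC)c1
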